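**Retrosynthetic overview**
1. Atom labels Cn follow the target SMILES: C1 is the exocyclic CH2, C2–C6/C9/C26 form the seven-membered ring, C9–C12/C26 the cyclopentane, C14/C15 the side chain, and C20–C25 the lactone. The plan rests on one feature. Inside the seven-membered ring the gem-dimethyl carbon C6 is bonded to the ring-fusion methine C9, and C2, on the other side of C26, can be carried as an enol ether.
2. The C6–C9 bond is cut by a retro-Cope operation. Hydroazulene dienol silyl ether 12 goes back to cis-divinylcyclopropane 11 (ring C2–C3–C4, cyclopentenyl on C2, isobutenyl and an ester on C4).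
3. Compound 11 comes from siloxydiene 7 and vinyldiazoacetate 10 by chiral dirhodium cyclopropanation. Diene 7 comes from β-keto ester 1, with C12 set by asymmetric methylation and C2/C3 added by a Stille acetylation.
4. After the key step the C4 ester is deleted, C26 is protonated and C2 is methylenated. The C14 ester becomes a carbamate. Lithiation–borylation with a 3-furylboronate sets C14, a Matteson homologation adds C15, and the furan becomes the lactone (C20 by asymmetric conjugate reduction).
5. Ring order: cyclopentane (bought), cyclopropane (step 7, sacrificial), cycloheptane (step 8), butyrolactone (steps 19–21, from the furan).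

Key step: step 8

Notation: systematic names use azulene locants, while all "Cn" labels use the SMILES numbering above. "Az" is the 1,4,4-trimethyl-8-methylidene-cis-decahydroazulen-1-yl group of 19, bound through C12, with H9, H26 and the C12 side chain on one face and the C13 methyl on the other.
Assumption: the antipodes named for the chiral controllers in steps 1, 7 and 21 follow the sense known for the nearest substrate classes; both antipodes of each are commercial, so a reversed sense would be met by switching the antipode without changing the route.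
Remark: C4 in 13–15 and C21 in 28/29 are epimer mixtures at centres that later vanish, so they are drawn without descriptor.

**Step 1**
Reactants: 1 methyl 2-oxocyclopentane-1-carboxylate
Product: 2 methyl (1R)-1-methyl-2-oxocyclopentane-1-carboxylate
Conditions: MeI, (S,S)-3,3′-bis(3,4,5-trifluorophenyl) N-spiro-binaphthyl ammonium bromide (2 mol %), sat. aq. K2CO3, PhMe, −20 °C
Reagents that add atoms: iodomethane, CI
Why: Asymmetric phase-transfer alkylation of a cyclic β-keto ester, in which the chiral ammonium enolate ion pair exposes one enolate face to MeI and sets C12 (R); any minor enantiomer is removed later because catalyst-controlled step 7 turns it into a separable diastereomer.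

**Step 2**
Reactants: 2 methyl (1R)-1-methyl-2-oxocyclopentane-1-carboxylate
Product: 3 methyl (1R)-1-methyl-2-(trifluoromethylsulfonyloxy)cyclopent-2-ene-1-carboxylate
Conditions: KHMDS, THF, −78 °C; PhNTf2, −78 °C → 0 °C
Reagents that add atoms: N-phenylbis(trifluoromethanesulfonimide), O=S(=O)(N(c1ccccc1)S(=O)(=O)C(F)(F)F)C(F)(F)F
Why: Enolate O-triflation; only C9 carries enolisable hydrogens because C12 is quaternary, so only the C26=C9 enol triflate can form, and the non-nucleophilic base avoids retro-Dieckmann cleavage.

**Step 3**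
Reactants: 3 methyl (1R)-1-methyl-2-(trifluoromethylsulfonyloxy)cyclopent-2-ene-1-carboxylate; 4 tributyl(1-ethoxyvinyl)stannane
Product: 6 methyl (1R)-2-acetyl-1-methylcyclopent-2-ene-1-carboxylate, via ethoxydiene 5 (not isolated)
Conditions: Pd(PPh3)4 (5 mol %), LiCl, THF, 65 °C; then 1 M HCl, rt
Reagents that add atoms: water, O
Why: Stille coupling of an enol triflate with an α-alkoxyvinylstannane followed by acid hydrolysis of the enol ether is the standard acetyl-anion equivalent, and it brings in C2 and C3 without touching C12.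

**Step 4**
Reactants: 6 methyl (1R)-2-acetyl-1-methylcyclopent-2-ene-1-carboxylate
Product: 7 methyl (1R)-2-[1-(tert-butyldimethylsilyloxy)ethenyl]-1-methylcyclopent-2-ene-1-carboxylate
Conditions: TBSOTf, Et3N, CH2Cl2, 0 °C
Reagents that add atoms: tert-butyldimethylsilyl trifluoromethanesulfonate, CC(C)(C)[Si](C)(C)OS(=O)(=O)C(F)(F)F
Why: Soft enolisation (silyl triflate/amine) removes a proton from the C3 methyl group and gives the 2-siloxy-1,3-diene, the usual outcome for 1-acetylcycloalkenes.

**Step 5**
Reactants: 8 4-methylpent-3-enoic acid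
Product: 9 methyl 4-methylpent-3-enoate
Conditions: MeI, K2CO3, DMF, rt
Reagents that add atoms: iodomethane, CI
Why: Carboxylate O-alkylation under mild base avoids the acid-induced lactonisation and double-bond migration to which this β,γ-unsaturated acid is prone.

**Step 6**
Reactants: 9 methyl 4-methylpent-3-enoate
Product: 10 methyl 2-diazo-4-methylpent-3-enoate
Conditions: p-ABSA, DBU, MeCN, 0 °C → rt; kept cold and used at once
Reagents that add atoms: 4-acetamidobenzenesulfonyl azide, CC(=O)Nc1ccc(cc1)S(=O)(=O)N=[N+]=[N-]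
Why: Regitz diazo transfer to the doubly activated (allylic, α-ester) CH2 is the standard entry to vinyldiazoacetates, and prompt use forestalls closure of 10 to a 3H-pyrazole.

**Step 7**
Reactants: 7 methyl (1R)-2-[1-(tert-butyldimethylsilyloxy)ethenyl]-1-methylcyclopent-2-ene-1-carboxylate; 10 methyl 2-diazo-4-methylpent-3-enoate
Product: 11 methyl (1R,2S)-2-(tert-butyldimethylsilyloxy)-2-[(5R)-5-(methoxycarbonyl)-5-methylcyclopent-1-en-1-yl]-1-(2-methylprop-1-en-1-yl)cyclopropane-1-carboxylate (both alkenyl groups cis)
Conditions: Rh2(R-DOSP)4 (1 mol %), hexanes, −40 °C → 0 °C, slow addition of 10; Et3N-deactivated silica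
Reagents that add atoms: none
Why: Donor/acceptor rhodium-carbenoid cyclopropanation, in which the bulky carbenoid takes the terminal, most electron-rich C3=C2 bond rather than the trisubstituted ring alkene, places the cyclopentenyl arm cis to its own isobutenyl group and trans to the ester, and the chiral prolinate catalyst selects the alkene face, so C2 (S) and C4 (R) are set relative to C12.

**Step 8**
Reactants: 11 the cis-divinyl siloxycyclopropane ester of step 7
Product: 12 dimethyl (1R,3aS)-8-(tert-butyldimethylsilyloxy)-1,4,4-trimethyl-1,2,3,3a,4,7-hexahydroazulene-1,6-dicarboxylate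
Conditions: PhMe (dilute), BHT (cat.), base-washed sealed tube, 120 °C
Reagents that add atoms: none
Why: This is the thermal [3,3]-sigmatropic (Cope) rearrangement of a cis-1,2-divinylcyclopropane, the second half of the classical cyclopropanation/Cope route to cycloheptadienes: in the endo-boat array both alkenes fold over the three-membered ring, the donor/acceptor-weakened C2–C4 bond breaks while C6–C9 forms, and the π bonds move to C2=C26 (the TBS enol ether) and C4=C5 (conjugated with the ester). The seven-membered ring C2–C3–C4–C5–C6–C9–C26 is closed by sigmatropic ring expansion of the cyclopropane rather than by end-to-end cyclisation, and the released ring strain pays for joining a fully substituted carbon to a ring methine. The one new stereocentre, C9, is dictated by the cyclopropane configuration, because only the rotamer with C9 tucked under C3 can bond, so the (C2 S, C4 R) isomer presents the cyclopentene face bearing the C13 methyl group to C6 and H9 ends syn to the C12 ester. The step needs the concerted path to outrun heterolysis of the siloxy/ester-flanked bond and drift to five-membered rings, which the cis geometry, the unpolar medium and acid-free glass secure, and no cis alkyl C–H is available for a homodienyl 1,5-hydrogen shift. One C6 methyl group must point inwards in the boat, which makes 11 isolable and heating necessary, whereas C9 has only hydrogen in its inward position.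

**Step 9**
Reactants: 12 the hydroazulene dienol silyl ether diester of step 8
Product: 13 dimethyl (1R,3aS)-8-(tert-butyldimethylsilyloxy)-1,4,4-trimethyl-1,2,3,3a,4,5,6,7-octahydroazulene-1,6-dicarboxylate (C4 epimers)
Conditions: H2 (4 atm), 10 % Pd/C, EtOAc, rt
Reagents that add atoms: none
Why: Heterogeneous hydrogenation takes the conjugated trisubstituted C4=C5 bond while the tetrasubstituted, flanked silyl enol ether is left alone; the new C4 centre is uncontrolled and disappears in step 11.

**Step 10**
Reactants: 13 the saturated diester of step 9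
Product: 14 (3aS,1R)-8-(tert-butyldimethylsilyloxy)-1-(methoxycarbonyl)-1,4,4-trimethyl-1,2,3,3a,4,5,6,7-octahydroazulene-6-carboxylic acid (C4 epimers)
Conditions: Me3SnOH, ClCH2CH2Cl, 75 °C; brief cold 0.1 M HCl wash
Reagents that add atoms: trimethyltin hydroxide, C[Sn](C)(C)O
Why: Trimethyltin hydroxide hydrolysis cleaves unhindered methyl esters under nearly neutral conditions, so the secondary C4 ester reacts while the neopentylic tertiary C12 ester and the enol silane, which still masks the epimerisable C26, survive.

**Step 11**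
Reactants: 14 the C4 carboxylic acid of step 10
Product: 16 methyl (1R,3aS)-8-(tert-butyldimethylsilyloxy)-1,4,4-trimethyl-1,2,3,3a,4,5,6,7-octahydroazulene-1-carboxylate, via thiohydroxamate ester 15 (not isolated)
Conditions: 1-hydroxypyridine-2(1H)-thione, DCC, DMAP (cat.), CH2Cl2, 0 °C, dark; then t-BuSH, PhMe, hν (W lamp), rt
Reagents that add atoms: 1-hydroxypyridine-2(1H)-thione, ON1C=CC=CC1=S (its atoms stay in 15 only)
Why: Barton reductive decarboxylation, in which the thiohydroxamate ester fragments in a radical chain to the secondary C4 radical and the thiol quenches it faster than it can engage the homoallylic enol ether, erasing the C4 centre.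

**Step 12**
Reactants: 16 the enol silane monoester of step 11
Product: 17 methyl (1R,3aR,8aR)-1,4,4-trimethyl-8-oxodecahydroazulene-1-carboxylate (cis-fused)
Conditions: TBAF, AcOH, THF, −20 °C → 0 °C
Reagents that add atoms: none
Why: Buffered fluoride desilylation releases the enolate and protonates it at once under kinetic control; the lower face of C26 is flanked by C6 with its methyl groups and by the C13 methyl, the upper face only by H9 and the ester, so H26 should enter syn to H9 to give the cis fusion, and the weakly basic medium avoids later epimerisation.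

**Step 13**
Reactants: 17 the cis-fused keto ester of step 12
Product: 18 methyl (1R,3aR,8aS)-1,4,4-trimethyl-8-methylidenedecahydroazulene-1-carboxylate
Conditions: Zn, CH2Br2, TiCl4 (reagent pre-aged in THF), CH2Cl2, 0 °C → rt
Reagents that add atoms: dibromomethane, BrCBr
Why: Takai–Lombardo methylenation is non-basic, established for hindered and epimerisable ketones and leaves esters alone, so C26 is locked as an allylic methine before any base is used.

**Step 14**
Reactants: 18 the methylidene ester of step 13
Product: 19 [(1R,3aR,8aS)-1,4,4-trimethyl-8-methylidenedecahydroazulen-1-yl]methanol (Az–CH2OH)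
Conditions: LiAlH4, Et2O, 0 °C → rt
Reagents that add atoms: none
Why: Hydride reduction of the methyl ester to the neopentylic alcohol C14H2OH; the isolated alkene is inert and no stereocentre is touched.

**Step 15**
Reactants: 19 Az–CH2OH
Product: 20 Az–CH2 N,N-diisopropylcarbamate
Conditions: NaH, THF, 0 °C; i-Pr2NC(O)Cl, reflux
Reagents that add atoms: N,N-diisopropylcarbamoyl chloride, CC(C)N(C(C)C)C(=O)Cl
Why: Carbamoylation of the alkoxide installs the group that both directs α-lithiation and later acts as the leaving group.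

**Step 16**
Reactants: 20 Az–CH2 N,N-diisopropylcarbamate; 21 2-(furan-3-yl)-4,4,5,5-tetramethyl-1,3,2-dioxaborolane
Product: 24 2-[(S)-Az(furan-3-yl)methyl]-4,4,5,5-tetramethyl-1,3,2-dioxaborolane, via lithiated carbamate 22 (not isolated), via furyl boronate complex 23 (not isolated)
Conditions: s-BuLi, (+)-sparteine, Et2O, −78 °C; 21, −78 °C; MgBr2·OEt2, then reflux
Reagents that add atoms: sec-butyllithium, [Li]C(C)CC (lithium only, present in 22 and 23)
Why: Lithiation–borylation: (+)-sparteine directs removal of the pro-R hydrogen of the O-alkyl carbamate (neopentylic carbamates are known substrates), the boronic ester is captured with retention, and the furyl group migrates with inversion as the carbamate leaves (1,2-metallate rearrangement), so C14 is set by reagent control.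

**Step 17**
Reactants: 24 the secondary furyl boronic ester of step 16
Product: 26 (2S)-2-Az-2-(furan-3-yl)ethan-1-ol, via homologated boronic ester 25 (not isolated)
Conditions: BrCH2Cl, n-BuLi, Et2O, −78 °C → rt; then 2 M NaOH, 30 % H2O2, THF, 0 °C → rt
Reagents that add atoms: bromochloromethane, ClCBr; hydrogen peroxide, OO
Why: Matteson homologation with chloromethyllithium inserts C15 with retention at the migrating C14, and alkaline peroxide then oxidises the primary C–B bond without affecting furan or alkene.

**Step 18**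
Reactants: 26 (2S)-2-Az-2-(furan-3-yl)ethan-1-ol
Product: 27 (2S)-2-Az-2-(furan-3-yl)ethyl acetate
Conditions: Ac2O, pyridine, DMAP (cat.), CH2Cl2, rt
Reagents that add atoms: acetic anhydride, CC(=O)OC(C)=O
Why: Standard O-acylation, placed here so that no free C15 hydroxyl can later compete for the lactone carbonyl.

**Step 19**
Reactants: 27 (2S)-2-Az-2-(furan-3-yl)ethyl acetate
Product: 29 (2S)-2-Az-2-(2-hydroxy-5-oxo-2,5-dihydrofuran-3-yl)ethyl acetate (C21 epimers), via furan endoperoxide 28 (not isolated)
Conditions: O2, tetraphenylporphyrin (cat.), hν (visible), i-Pr2NEt, CH2Cl2, −78 °C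
Reagents that add atoms: dioxygen, O=O
Why: Furan photooxygenation ([4+2] with singlet oxygen) followed by Kornblum–DeLaMare-type opening, in which the hindered amine removes the unhindered C23–H so the carbonyl ends at C23 and the hemiacetal at C21; at −78 °C the furan reacts far faster than the 1,1-disubstituted alkene can undergo an ene reaction.

**Step 20**
Reactants: 29 the γ-hydroxybutenolide of step 19
Product: 31 (2S)-2-Az-2-(5-oxo-2,5-dihydrofuran-3-yl)ethyl acetate, via hydroxy acid 30 (not isolated)
Conditions: NaBH4, THF/EtOH, 0 °C; then 1 M HCl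
Reagents that add atoms: none
Why: Borohydride reduces the aldehyde tautomer of the γ-hydroxybutenolide and the (Z)-γ-hydroxy acid relactonises on acidification, the usual conversion into a β-substituted butenolide; the acetate survives the short cold exposure.

**Step 21**
Reactants: 31 the butenolide of step 20
Product: 32 (2R)-2-[(3R)-5-oxooxolan-3-yl]-2-[(1R,3aR,8aS)-1,4,4-trimethyl-8-methylidenedecahydroazulen-1-yl]ethyl acetate (target)
Conditions: Cu(OAc)2·H2O (5 mol %), (R)-DTBM-SEGPHOS (5 mol %), (EtO)2MeSiH, t-BuOH, PhMe, 0 °C → rt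
Reagents that add atoms: none
Why: Copper hydride-catalysed asymmetric 1,4-reduction of a β-substituted butenolide, in which the ligated CuH delivers hydride to one face of C20 (catalyst control, R), ignores the isolated alkene and the acetate, and the alkoxide-free copper acetate protocol avoids deprotonating the vinylogously acidic C14–H.

**Compound list**
1 | methyl 2-oxocyclopentane-1-carboxylate | COC(=O)C1CCCC1=O | starting material
2 | methyl (1R)-1-methyl-2-oxocyclopentane-1-carboxylate | O=C1CCC[C@@]1(C)C(=O)OC | intermediate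
3 | methyl (1R)-1-methyl-2-(trifluoromethylsulfonyloxy)cyclopent-2-ene-1-carboxylate | O=S(=O)(OC1=CCC[C@@]1(C)C(=O)OC)C(F)(F)F | intermediate
4 | tributyl(1-ethoxyvinyl)stannane | CCCC[Sn](CCCC)(CCCC)C(=C)OCC | starting material
5 | methyl (1R)-2-(1-ethoxyethenyl)-1-methylcyclopent-2-ene-1-carboxylate | C=C(OCC)C1=CCC[C@@]1(C)C(=O)OC | intermediate
6 | methyl (1R)-2-acetyl-1-methylcyclopent-2-ene-1-carboxylate | CC(=O)C1=CCC[C@@]1(C)C(=O)OC | intermediate
7 | methyl (1R)-2-[1-(tert-butyldimethylsilyloxy)ethenyl]-1-methylcyclopent-2-ene-1-carboxylate | C=C(O[Si](C)(C)C(C)(C)C)C1=CCC[C@@]1(C)C(=O)OC | intermediate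
8 | 4-methylpent-3-enoic acid | CC(C)=CCC(=O)O | starting material
9 | methyl 4-methylpent-3-enoate | CC(C)=CCC(=O)OC | intermediate
10 | methyl 2-diazo-4-methylpent-3-enoate | CC(C)=CC(=[N+]=[N-])C(=O)OC | intermediate
11 | cis-divinyl siloxycyclopropane ester (C2 S, C4 R, C12 R) | CC(C)=C[C@]1(C(=O)OC)C[C@]1(O[Si](C)(C)C(C)(C)C)C2=CCC[C@@]2(C)C(=O)OC | intermediate
12 | hydroazulene dienol silyl ether diester (1R,3aS) | CC(C)(C)[Si](C)(C)OC1=C2[C@](C)(C(=O)OC)CC[C@H]2C(C)(C)C=C(C(=O)OC)C1 | intermediate
13 | C4=C5-saturated enol silane diester (C4 epimers) | CC(C)(C)[Si](C)(C)OC1=C2[C@](C)(C(=O)OC)CC[C@H]2C(C)(C)CC(C(=O)OC)C1 | intermediate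
14 | C4 carboxylic acid, C12 methyl ester, enol silane (C4 epimers) | CC(C)(C)[Si](C)(C)OC1=C2[C@](C)(C(=O)OC)CC[C@H]2C(C)(C)CC(C(=O)O)C1 | intermediate
15 | 2-thioxopyridin-1(2H)-yl ester of 14 | CC(C)(C)[Si](C)(C)OC1=C2[C@](C)(C(=O)OC)CC[C@H]2C(C)(C)CC(C(=O)ON3C=CC=CC3=S)C1 | intermediate
16 | methyl (1R,3aS)-8-(tert-butyldimethylsilyloxy)-1,4,4-trimethyl-1,2,3,3a,4,5,6,7-octahydroazulene-1-carboxylate | CC(C)(C)[Si](C)(C)OC1=C2[C@](C)(C(=O)OC)CC[C@H]2C(C)(C)CCC1 | intermediate
17 | methyl (1R,3aR,8aR)-1,4,4-trimethyl-8-oxodecahydroazulene-1-carboxylate | O=C1CCCC(C)(C)[C@@H]2CC[C@@](C)(C(=O)OC)[C@H]12 | intermediate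
18 | methyl (1R,3aR,8aS)-1,4,4-trimethyl-8-methylidenedecahydroazulene-1-carboxylate | C=C1CCCC(C)(C)[C@@H]2CC[C@@](C)(C(=O)OC)[C@H]12 | intermediate
19 | [(1R,3aR,8aS)-1,4,4-trimethyl-8-methylidenedecahydroazulen-1-yl]methanol | C=C1CCCC(C)(C)[C@@H]2CC[C@@](C)(CO)[C@H]12 | intermediate
20 | Az–CH2 N,N-diisopropylcarbamate | C=C1CCCC(C)(C)[C@@H]2CC[C@@](C)(COC(=O)N(C(C)C)C(C)C)[C@H]12 | intermediate
21 | 2-(furan-3-yl)-4,4,5,5-tetramethyl-1,3,2-dioxaborolane | CC1(C)OB(OC1(C)C)c2ccoc2 | starting material
22 | (R)-α-lithio carbamate, (+)-sparteine complex (ligand not drawn) | C=C1CCCC(C)(C)[C@@H]2CC[C@@](C)([C@@H]([Li])OC(=O)N(C(C)C)C(C)C)[C@H]12 | intermediate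
23 | lithium furyl(α-carbamoyloxyalkyl) pinacol boronate | C=C1CCCC(C)(C)[C@@H]2CC[C@@](C)([C@@H]([B-]3(c4ccoc4)OC(C)(C)C(C)(C)O3)OC(=O)N(C(C)C)C(C)C)[C@H]12.[Li+] | intermediate
24 | 2-[(S)-Az(furan-3-yl)methyl]-4,4,5,5-tetramethyl-1,3,2-dioxaborolane | C=C1CCCC(C)(C)[C@@H]2CC[C@@](C)([C@H](B3OC(C)(C)C(C)(C)O3)c4ccoc4)[C@H]12 | intermediate
25 | 2-[(2S)-2-Az-2-(furan-3-yl)ethyl]-4,4,5,5-tetramethyl-1,3,2-dioxaborolane | C=C1CCCC(C)(C)[C@@H]2CC[C@@](C)([C@H](CB3OC(C)(C)C(C)(C)O3)c4ccoc4)[C@H]12 | intermediate
26 | (2S)-2-Az-2-(furan-3-yl)ethan-1-ol | C=C1CCCC(C)(C)[C@@H]2CC[C@@](C)([C@H](CO)c3ccoc3)[C@H]12 | intermediate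
27 | (2S)-2-Az-2-(furan-3-yl)ethyl acetate | C=C1CCCC(C)(C)[C@@H]2CC[C@@](C)([C@H](COC(C)=O)c3ccoc3)[C@H]12 | intermediate
28 | furan endoperoxide (2,3,7-trioxabicyclo[2.2.1]hept-5-ene) of 27 | C=C1CCCC(C)(C)[C@@H]2CC[C@@](C)([C@H](COC(C)=O)C3=CC4OOC3O4)[C@H]12 | intermediate
29 | (2S)-2-Az-2-(2-hydroxy-5-oxo-2,5-dihydrofuran-3-yl)ethyl acetate (C21 epimers) | C=C1CCCC(C)(C)[C@@H]2CC[C@@](C)([C@H](COC(C)=O)C3=CC(=O)OC3O)[C@H]12 | intermediate
30 | (2Z,4S)-5-acetoxy-4-Az-3-(hydroxymethyl)pent-2-enoic acid | C=C1CCCC(C)(C)[C@@H]2CC[C@@](C)([C@H](COC(C)=O)/C(CO)=C/C(=O)O)[C@H]12 | intermediate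
31 | (2S)-2-Az-2-(5-oxo-2,5-dihydrofuran-3-yl)ethyl acetate | C=C1CCCC(C)(C)[C@@H]2CC[C@@](C)([C@H](COC(C)=O)C3=CC(=O)OC3)[C@H]12 | intermediate
32 | CNP0235949.1, (2R)-2-[(3R)-5-oxooxolan-3-yl]-2-[(1R,3aR,8aS)-1,4,4-trimethyl-8-methylidenedecahydroazulen-1-yl]ethyl acetate | C=C1CCCC(C)(C)[C@@H]2CC[C@@](C)([C@H](COC(C)=O)[C@@H]3COC(=O)C3)[C@H]12 | target

**Step count**
Total steps: 21. Longest linear sequence: 19 (steps 1–4 and 7–21). Steps 5–6 form the two-step side branch to 10.

**The three steps most likely to fail**

**Step 8 (key step).**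
- What may go wrong: the inward-pointing C6 methyl group may raise the barrier so far that other processes overtake the [3,3] shift. These are heterolysis of the siloxy/ester-flanked C2–C4 bond, cis/trans leakage with loss of the stereochemical information, and drift to five-membered rings.
- Fallback (sets out from 11, returns at 17): the same C6–C9 bond is made by a radical conjugate addition instead of a pericyclic shift. Buffered fluoride (TBAF/AcOH, THF) opens the 2-siloxycyclopropanecarboxylate to the γ-keto ester methyl (1R)-2-[3-(methoxycarbonyl)-5-methylhex-4-enoyl]-1-methylcyclopent-2-ene-1-carboxylate F1. Iron-catalysed hydrogen-atom transfer (Fe(acac)3, PhSiH3, EtOH, 60 °C) places hydrogen on C5, and the tertiary C6 radical adds in 7-endo fashion to the enone β-carbon C9. This gives dimethyl 1,4,4-trimethyl-8-oxodecahydroazulene-1,6-dicarboxylate F2. C9 and C26 then rest on substrate control by C12, and the isomers would have to be separated. Me3SnOH frees the C4 acid 1-(methoxycarbonyl)-1,4,4-trimethyl-8-oxodecahydroazulene-6-carboxylic acid F3. Its 2-thioxopyridin-1(2H)-yl ester F4 is photolysed with t-BuSH to reach 17.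

**Step 16.**
- What may go wrong: deprotonation at the neopentylic C14 may be slow or mismatched with the substrate. Boronate formation may reverse, or the 1,2-migration next to the quaternary C12 may be sluggish.
- Fallback (sets out from 19, returns at 25): C14 is set by a catalytic Cu–B addition/protonation instead of a carbenoid homologation. Dess–Martin oxidation of 19 gives the aldehyde Az–CHO F5. 3-Furyllithium (3-bromofuran, n-BuLi, −78 °C) gives the carbinol Az–CH(OH)(furan-3-yl) F6. A second Dess–Martin oxidation gives the non-enolisable ketone Az–C(O)(furan-3-yl) F7. Wittig methylenation (Ph3P=CH2, PhMe, heat) gives the heteroaryl alkene Az–C(=CH2)(furan-3-yl) F8. Copper-catalysed enantioselective protoboration (B2pin2, MeOH, chiral NHC–Cu) acts only on the furan-conjugated alkene, putting boron on C15 and hydrogen on C14. This gives 25, which is oxidised as in step 17.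

**Step 21.**
- What may go wrong: the very hindered β-carbon may slow hydrocupration. The resident C14 centre may also override the ligand, giving poor facial selectivity at C20.
- Fallback (sets out from 29, returns at 32): control is handed to a neighbouring resident stereocentre. MeOH/CSA converts 29 into its methyl pseudo-esters. The (21R) epimer (2S)-2-Az-2-[(2R)-2-methoxy-5-oxo-2,5-dihydrofuran-3-yl]ethyl acetate F9 is separated, and the other epimer is re-equilibrated with acid. Achiral copper hydride (Stryker's reagent, PhMe) adds hydride to C20 anti to the adjacent C21 methoxy group to give the saturated methoxy lactone F10. Mild aqueous acid gives the lactol F11. NaBH4 reduces its aldehyde form to the hydroxy acid F12, which closes to 32 on acidification.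

**Further compounds**
F1 | step 8 | methyl (1R)-2-[3-(methoxycarbonyl)-5-methylhex-4-enoyl]-1-methylcyclopent-2-ene-1-carboxylate | CC(C)=CC(CC(=O)C1=CCC[C@@]1(C)C(=O)OC)C(=O)OC
F2 | step 8 | dimethyl 1,4,4-trimethyl-8-oxodecahydroazulene-1,6-dicarboxylate | O=C1CC(C(=O)OC)CC(C)(C)[C@@H]2CC[C@@](C)(C(=O)OC)[C@H]12
F3 | step 8 | 1-(methoxycarbonyl)-1,4,4-trimethyl-8-oxodecahydroazulene-6-carboxylic acid | O=C1CC(C(=O)O)CC(C)(C)[C@@H]2CC[C@@](C)(C(=O)OC)[C@H]12
F4 | step 8 | 2-thioxopyridin-1(2H)-yl ester of F3 | O=C1CC(C(=O)ON3C=CC=CC3=S)CC(C)(C)[C@@H]2CC[C@@](C)(C(=O)OC)[C@H]12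
F5 | step 16 | Az–CHO | C=C1CCCC(C)(C)[C@@H]2CC[C@@](C)(C=O)[C@H]12
F6 | step 16 | Az–CH(OH)(furan-3-yl) | C=C1CCCC(C)(C)[C@@H]2CC[C@@](C)(C(O)c3ccoc3)[C@H]12
F7 | step 16 | Az–C(O)(furan-3-yl) | C=C1CCCC(C)(C)[C@@H]2CC[C@@](C)(C(=O)c3ccoc3)[C@H]12
F8 | step 16 | Az–C(=CH2)(furan-3-yl) | C=C1CCCC(C)(C)[C@@H]2CC[C@@](C)(C(=C)c3ccoc3)[C@H]12
F9 | step 21 | (2S)-2-Az-2-[(2R)-2-methoxy-5-oxo-2,5-dihydrofuran-3-yl]ethyl acetate | C=C1CCCC(C)(C)[C@@H]2CC[C@@](C)([C@H](COC(C)=O)C3=CC(=O)O[C@H]3OC)[C@H]12
F10 | step 21 | saturated methoxy lactone (C20 R, C21 R) | C=C1CCCC(C)(C)[C@@H]2CC[C@@](C)([C@H](COC(C)=O)[C@@H]3[C@H](OC)OC(=O)C3)[C@H]12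
F11 | step 21 | lactol (2-hydroxy-5-oxooxolan-3-yl compound) | C=C1CCCC(C)(C)[C@@H]2CC[C@@](C)([C@H](COC(C)=O)[C@@H]3C(O)OC(=O)C3)[C@H]12
F12 | step 21 | hydroxy acid, 5-acetoxy-4-Az-3-(hydroxymethyl)pentanoic acid | C=C1CCCC(C)(C)[C@@H]2CC[C@@](C)([C@H](COC(C)=O)[C@H](CO)CC(=O)O)[C@H]12
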